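# Synthesis plan for CNP0243830.4 (target 36): a succinate-linchpin double Ireland–Claisen route

## The problem

Target 36 consists of two differently rearranged drimane-type decalins joined by a CH2–CH2 tether. Each decalin is numbered C1–C10 like a drimane and viewed in the steroid orientation (α = below the plane). The eastern unit E has 4,4-Me2, 5α-H, 8β-Me, 9β-Me and a C1=C10 alkene. The western unit W has 4β-Me, a C5=C6 alkene, 10β-H, 9α-Me, 9β-CH2Ar and 8α-Me. The tether is C11 (on E-C9, α) and C12 (on W-C4, α).

The hardest bond set is E-C9–C11–C12–W-C4: two quaternary stereocentres separated by two methylenes, so any union of two finished halves has to use neopentyl partners. Each of these quaternary carbons also sits next to a ring-fusion trisubstituted alkene (E-C10=C1, W-C5=C6) whose position must be exact and which acid would move by 1,2-shifts.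

There are seven stereocentres. The two decalins are too far apart to relay, so each needs its own absolute control. Within E, C5 can steer C8 but nothing steers C9. Within W, C8 can steer C9 and C10, but C4 is insulated from them by sp2 C5.

The aryl bis(hydrogen sulfate) is acid-labile and the free hydroquinone is air-sensitive, so both must be unveiled last.

The feature that opens the problem is that both quaternary carbons are allylic in the same sense: E-C9–C10=C1 (alkene reaching into ring A of E) and W-C4–C5=C6 (alkene reaching into ring B of W). Each is therefore the terminus of a [3,3] shift from an oxygen on E-C1 or W-C6, and C11–C12 are the two α-carbons of succinic acid.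

## Retrosynthesis

**36 ⇒ 34 ⇒ 32.** The two S–O bonds are cut first and the phenols are traced to methyl ethers. Sulfates cannot pass through enolate, organometallic or radical steps. Methyl ethers survive LDA, Grignard reagents, Li/NH3 and thiyl radicals, and their oxidative removal through quinone 33 leaves hindered trisubstituted alkenes alone. Precursor 32 is a pure hydrocarbon skeleton with two OMe groups.

**32 ⇒ 30.** A carboxyl group is added to each tether carbon (C11 and C12). This costs two carbons that are later lost as CO2, but it turns the tether into a 2,3-disubstituted succinic acid, the retron of two ester-enolate Claisen shifts. The forward reaction must remove both carboxyls by hydrogen transfer faster than the homoallylic radicals can rearrange.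

**30 ⇒ 27 (key disconnection).** The bonds E-C9–C11 and W-C4–C12 are cut, with both alkenes moved back to E-C9=C10 and W-C4=C5 and oxygen placed on E-C1 and W-C6. Cutting C11–C12 instead would leave both quaternary centres to be made separately and joined through neopentyl carbons. The chosen cut removes both quaternary stereocentres, both alkene-position problems and the tether at once. What remains is the bis-allylic succinate 27, which falls apart at two ester bonds into alcohol 10 (14 carbons), succinic anhydride 11 and alcohol 26 (22 carbons), via half-ester 12. The forward reaction must enolise both ester arms, then rearrange twice onto tetrasubstituted alkene termini with suprafacial transfer of the carbinol configurations.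

**10 ⇒ 9 ⇒ 7 ⇒ 4 + 3.** The E-C1 carbinol comes from enone 9 by reagent-controlled reduction. The E-C9=C10 bond of 9 is an intramolecular aldol condensation of the diketone 8 released from ketal 7. The E-C5–C6 bond of 7 is a catalytic enantioselective conjugate addition of the side chain of bromide 3 to commercial enone 4. Bromide 3 comes in two steps from lactone 1 via bromo ketone 2. E-C8 is left to equilibrate in 9, where the wanted epimer avoids A(1,2) strain.

**26 ⇒ 25 ⇒ 23 ⇒ 22 ⇒ 21 ⇒ 18 + 19, and 18 ⇒ 16 ⇒ 13 + 14.** The W-C6 carbinol comes from enone 25, again an aldol condensation product (W-C4=C5 bond) of the diketone 24 released from ketal 23.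

The all-cis ketone 23 cannot be made by adding carbon to W-C10, because cuprates add trans to a 5-substituent. The side chain is therefore put on an sp2 W-C10 (enone 22) and hydrogen is delivered last. Enone 22 arises by Grignard addition of 19 (via reagent 20) to enone 18 and oxidative 1,3-transposition of alcohol 21.

Enone 18 is the dehydrogenation product of ketone 16 (through silyl enol ether 17). The vicinal W-C8/W-C9 pair of 16 is set in one operation from 2-methylcyclohexenone 13 and benzyl chloride 14 by asymmetric methyl addition and anti alkylation of the enolate 15.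

## Roads not taken

**Alternative 1:** Cut the C11–C12 bond (the obvious cut). The forward key step is a Julia–Kocienski olefination of eastern aldehyde A1 with the anion of western sulfone A2, then reduction of the resulting alkene A3.
- Each quaternary centre must be built on its own and trimmed to a one-carbon handle (a Claisen product carries two carbons, so each half needs a degradation).
- A neopentyl-type sulfone anion must attack a neopentyl aldehyde.
- The alkene of A3 must be reduced beside two trisubstituted ones.
- The chosen plan forms the same two hindered bonds intramolecularly, from simpler alcohols, and buys the tether as succinic anhydride.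

**Alternative 2:** Cut W-C4–C12. The forward key step is deconjugative α-alkylation of the dienolate of the 4-methyl-Δ4-3-ketone A4 with eastern iodide A5 to give A6, followed by removal of the C3 ketone.
- The step is attractive because it makes W-C4 and the C5=C6 alkene together.
- With no angular substituent on W-C10, stereoelectronically preferred axial attack puts the incoming chain on the β-face, which gives the C4 epimer of A6.
- The carbonyl next to the new quaternary centre would then need a Wolff–Kishner-type removal.
- A5 still needs E-C9 to be made separately.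
- In the chosen plan, W-C4 is dictated by a carbinol set under reagent control.

**Alternative 3:** Follow the biogenesis. The forward key step is a Lewis-acid (BF3·OEt2) 1,2-hydride/1,2-methyl shift cascade on an 8(12)-drimene such as A7 (from (+)-sclareolide), to give the C1=C10 alkene of A8.
- The terminating proton loss favours the tetrasubstituted C5=C10 alkene or gives mixtures, and nothing in A7 can direct it.
- Unit W would need a different, three-shift cascade on a skeleton with a non-natural C4 centre that no chiral-pool drimane supplies.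
- The halves would still have to be joined across two neopentyl carbons.
- The chosen plan fixes each alkene by the position of an oxygen atom.

Key step: step 15

## Remarks before the steps

- The target is drawn as the free bis(hydrogen sulfate). It is delivered in that form by cold cation exchange of its pyridinium salt, and should be handled cold because aryl hydrogen sulfates hydrolyse in acid.
- C11 and C12 in compounds 29–31 are formed without control and are left undefined in the SMILES, since both become CH2.
- The side-chain methine of 7 and 8 and the carbinol carbon of 21 are likewise undefined.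

## Route

**Step 1**
Reactants: 1 3-acetyl-3-methyloxolan-2-one
Product: 2 5-bromo-3-methylpentan-2-one
Conditions: 48% aq HBr, 80 °C
Reagents that add atoms: hydrogen bromide, SMILES Br
Why: Acid-mediated opening of the lactone by bromide at the O–CH2 carbon and decarboxylation of the β-keto acid, the classical α-acyl-butyrolactone to γ-halo ketone conversion; the stereocentre is irrelevant because it is equilibrated in step 4.

**Step 2**
Reactants: 2 5-bromo-3-methylpentan-2-one
Product: 3 2-(4-bromobutan-2-yl)-2-methyl-1,3-dioxolane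
Conditions: ethylene glycol, TsOH (cat.), toluene, reflux, water separator
Reagents that add atoms: ethylene glycol, SMILES OCCO
Why: Standard acid-catalysed ketalisation with azeotropic water removal; it masks the ketone so that an organometallic reagent can be made from the bromide.

**Step 3**
Reactants: 3 2-(4-bromobutan-2-yl)-2-methyl-1,3-dioxolane; 4 4,4-dimethylcyclohex-2-en-1-one
Product: 7 (3R)-4,4-dimethyl-3-[3-(2-methyl-1,3-dioxolan-2-yl)butyl]cyclohexan-1-one, via Grignard reagent 5 (not isolated), via dialkylzinc 6 (not isolated)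
Conditions: 3, Mg, THF, 40 °C; ZnCl2 (0.5 equiv), then 1,4-dioxane, filter; Cu(OTf)2 (2 mol%), BINOL-derived phosphoramidite (4 mol%), 4, toluene, −30 °C; aq NH4Cl
Reagents that add atoms: none
Why: Copper-catalysed enantioselective conjugate addition of a functionalised dialkylzinc to a cyclohexenone, the first half of the known asymmetric annulation of cyclohexenones, which tolerates the gem-dimethyl group next to the β-carbon. The ligand enantiomer is chosen to give the (3R)-ketone, which fixes E-C5 (5α-H).

**Step 4**
Reactants: 7 (3R)-4,4-dimethyl-3-[3-(2-methyl-1,3-dioxolan-2-yl)butyl]cyclohexan-1-one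
Product: 9 (4aS,7S)-4,4,7,8-tetramethyl-3,4,4a,5,6,7-hexahydronaphthalen-1(2H)-one, via diketone 8 (not isolated)
Conditions: 2 M HCl, THF, rt; then KOH, MeOH, reflux (prolonged)
Reagents that add atoms: none
Why: Ketal hydrolysis then intramolecular aldol condensation; only attack of E-C10 on the methyl ketone can dehydrate (the other six-ring closure is a bridged aldol without an α-hydrogen), so the tetrasubstituted enone is the sink. Base equilibrates E-C8 through the dienolate towards the epimer whose methyl is pseudoaxial and free of A(1,2) strain with the C9 methyl, which is the required 8β-Me; residual epimer is removed after step 5.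

**Step 5**
Reactants: 9 (4aS,7S)-4,4,7,8-tetramethyl-3,4,4a,5,6,7-hexahydronaphthalen-1(2H)-one
Product: 10 (1S,4aS,7S)-4,4,7,8-tetramethyl-1,2,3,4,4a,5,6,7-octahydronaphthalen-1-ol
Conditions: (R)-2-methyl-CBS-oxazaborolidine (20 mol%), catecholborane, toluene, −78 °C; aq NaOH
Reagents that add atoms: none
Why: CBS reduction with the alkenyl side as the large group gives the (1S)-carbinol (1α-OH, axial in ring A), which is also the product of equatorial attack by a bulky hydride, so reagent and substrate are matched. This carbinol later dictates E-C9; material from the minor enantiomer of step 3 becomes a separable diastereomer here.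

**Step 6**
Reactants: 10 (1S,4aS,7S)-4,4,7,8-tetramethyl-1,2,3,4,4a,5,6,7-octahydronaphthalen-1-ol; 11 succinic anhydride
Product: 12 4-oxo-4-{[(1S,4aS,7S)-4,4,7,8-tetramethyl-1,2,3,4,4a,5,6,7-octahydronaphthalen-1-yl]oxy}butanoic acid
Conditions: DMAP, Et3N, CH2Cl2, rt
Reagents that add atoms: none
Why: DMAP-catalysed acylation of a secondary alcohol by a cyclic anhydride under basic conditions, which leaves the ionisable allylic C–O bond and its configuration untouched.

**Step 7**
Reactants: 13 2-methylcyclohex-2-en-1-one; 14 2-(chloromethyl)-1,4-dimethoxybenzene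
Product: 16 (2S,3R)-2-(2,5-dimethoxybenzyl)-2,3-dimethylcyclohexan-1-one, via magnesium enolate 15 (not isolated)
Conditions: MeMgBr (1.2 equiv), Cu(OTf)2 (3 mol%), chiral imidazolinium salt (4 mol%), Et2O, 0 °C; then 14, Bu4NI (10 mol%), DMPU, THF, 0 °C to rt
Reagents that add atoms: methylmagnesium bromide, SMILES C[Mg]Br
Why: Copper-catalysed enantioselective conjugate addition of a Grignard reagent to an α-substituted cyclohexenone, followed by C-alkylation of the regiodefined magnesium enolate. The catalyst sets W-C8 (3R), and the benzyl halide enters anti to the new neighbouring methyl, giving cis methyls and a trans arylmethyl group at W-C9.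

**Step 8**
Reactants: 16 (2S,3R)-2-(2,5-dimethoxybenzyl)-2,3-dimethylcyclohexan-1-one
Product: 18 (5R,6S)-6-(2,5-dimethoxybenzyl)-5,6-dimethylcyclohex-2-en-1-one, via silyl enol ether 17 (not isolated)
Conditions: LDA, TMSCl, THF, −78 °C; then Pd(OAc)2 (1.05 equiv), MeCN, rt
Reagents that add atoms: none
Why: Saegusa–Ito oxidation; the ketone can enolise only towards its CH2 side because the other α-carbon is quaternary, so the enone regiochemistry is unambiguous and the electron-rich arene is not exposed to a quinone oxidant.

**Step 9**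
Reactants: 18 (5R,6S)-6-(2,5-dimethoxybenzyl)-5,6-dimethylcyclohex-2-en-1-one; 19 2-(3-chloropropyl)-2-methyl-1,3-dioxolane
Product: 21 (5R,6S)-6-(2,5-dimethoxybenzyl)-5,6-dimethyl-1-[3-(2-methyl-1,3-dioxolan-2-yl)propyl]cyclohex-2-en-1-ol, via Grignard reagent 20 (not isolated)
Conditions: 19, Mg, THF, 45 °C; then 18, LaCl3·2LiCl (0.3 equiv), THF, 0 °C; aq NH4Cl
Reagents that add atoms: none
Why: 1,2-Addition of a primary Grignard reagent to an enone that has no α-hydrogen on its hindered side; the lanthanum salt favours carbonyl addition over reduction. The new carbinol configuration is irrelevant because the carbon becomes sp2 in step 10.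

**Step 10**
Reactants: 21 (5R,6S)-6-(2,5-dimethoxybenzyl)-5,6-dimethyl-1-[3-(2-methyl-1,3-dioxolan-2-yl)propyl]cyclohex-2-en-1-ol
Product: 22 (4S,5R)-4-(2,5-dimethoxybenzyl)-4,5-dimethyl-3-[3-(2-methyl-1,3-dioxolan-2-yl)propyl]cyclohex-2-en-1-one
Conditions: pyridinium chlorochromate (C5H5NH[CrO3Cl], 2 equiv), NaOAc, 4 Å MS, CH2Cl2, rt
Reagents that add atoms: pyridinium chlorochromate, SMILES [O-][Cr](=O)(=O)Cl.c1cc[nH+]cc1
Why: Babler–Dauben oxidative transposition: [3,3] shift of the tertiary allylic chromate ester and oxidation of the resulting secondary ester. This moves oxygen to W-C6 and leaves the side chain on an sp2 W-C10; acetate buffering protects the ketal.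

**Step 11**
Reactants: 22 (4S,5R)-4-(2,5-dimethoxybenzyl)-4,5-dimethyl-3-[3-(2-methyl-1,3-dioxolan-2-yl)propyl]cyclohex-2-en-1-one
Product: 23 (3S,4S,5R)-4-(2,5-dimethoxybenzyl)-4,5-dimethyl-3-[3-(2-methyl-1,3-dioxolan-2-yl)propyl]cyclohexan-1-one
Conditions: Li (2.5 equiv), NH3(l)–THF, t-BuOH (1 equiv), −78 °C; then solid NH4Cl
Reagents that add atoms: none
Why: Dissolving-metal reduction of the enone; the β-carbon is protonated axially in the chair-like intermediate that keeps both the side chain and the C5 methyl equatorial, giving the cis-3,5 (all-cis) ketone with 10β-H. Limited lithium and a single equivalent of proton source keep the aryl ether ring from Birch reduction.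

**Step 12**
Reactants: 23 (3S,4S,5R)-4-(2,5-dimethoxybenzyl)-4,5-dimethyl-3-[3-(2-methyl-1,3-dioxolan-2-yl)propyl]cyclohexan-1-one
Product: 25 (3R,4S,4aR)-4-(2,5-dimethoxybenzyl)-3,4,8-trimethyl-3,4,4a,5,6,7-hexahydronaphthalen-1(2H)-one, via diketone 24 (not isolated)
Conditions: 2 M HCl, THF, rt; then KOH, MeOH, 65 °C
Reagents that add atoms: none
Why: Ketal hydrolysis and intramolecular aldol condensation as in step 4; only attack of W-C5 on the side-chain ketone gives a conjugated enone, and none of the three stereocentres is α to a carbonyl, so none can epimerise.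

**Step 13**
Reactants: 25 (3R,4S,4aR)-4-(2,5-dimethoxybenzyl)-3,4,8-trimethyl-3,4,4a,5,6,7-hexahydronaphthalen-1(2H)-one
Product: 26 (1S,3R,4S,4aR)-4-(2,5-dimethoxybenzyl)-3,4,8-trimethyl-1,2,3,4,4a,5,6,7-octahydronaphthalen-1-ol
Conditions: (R)-2-methyl-CBS-oxazaborolidine (20 mol%), catecholborane, toluene, −78 °C; aq NaOH
Reagents that add atoms: none
Why: CBS reduction under reagent control gives the (1S)-carbinol (6α-OH), the product of axial hydride attack on the β-face of ring B, which carries only axial hydrogens. This configuration later dictates W-C4.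

**Step 14**
Reactants: 12 4-oxo-4-{[(1S,4aS,7S)-4,4,7,8-tetramethyl-1,2,3,4,4a,5,6,7-octahydronaphthalen-1-yl]oxy}butanoic acid; 26 (1S,3R,4S,4aR)-4-(2,5-dimethoxybenzyl)-3,4,8-trimethyl-1,2,3,4,4a,5,6,7-octahydronaphthalen-1-ol
Product: 27 mixed succinate diester of alcohols 10 and 26
Conditions: DCC, DMAP (cat.), CH2Cl2, 0 °C to rt
Reagents that add atoms: none
Why: Steglich esterification; it joins the three components through a second trivial ester bond under neutral conditions, and any material from minor enantiomers becomes a separable diastereomer.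

**Step 15**
Reactants: 27 mixed succinate diester of alcohols 10 and 26
Product: 30 2,3-disubstituted succinic acid carrying unit E (through E-C9) on C11 and unit W (through W-C4) on C12, via bis(silyl ketene acetal) 28 (not isolated), via bis(trimethylsilyl) ester 29 (not isolated)
Conditions: LDA (2.5 equiv), TMSCl–Et3N (3 equiv), THF, −78 °C to rt; then toluene, 90 °C; 1 M HCl
Reagents that add atoms: none
Why: This is an Ireland–Claisen rearrangement run twice in one flask: double deprotonation and O-silylation of the succinate gives the bis(silyl ketene acetal) 28, a 1,4-dioxygenated butadiene whose two termini are C11 and C12. Each terminus then bonds to the γ-carbon of its own allyl ester through a six-membered cyclic [3,3] transition state; no ring is closed, and two C–O bonds are exchanged for the C11–E-C9 and C12–W-C4 bonds. The closest known reaction type is the ester-enolate Claisen rearrangement of allylic esters onto fully substituted alkene termini, including its two-fold use on bis-allylic diesters. The alkene transposition is built in: E-C9=C10 becomes C10=C1 and W-C4=C5 becomes C5=C6, exactly the two trisubstituted alkenes of the target. E-C9 is controlled by the E-C1 carbinol (step 5) and W-C4 by the W-C6 carbinol (step 13), because the shift is suprafacial on the allyl unit and the new bond forms on the α-face from which each C–O bond leaves. In unit E the 1α-ester is axial in the ring-A chair and aligned with the π bond, whereas in unit W the 6α-ester is pushed out of the alkene plane by A(1,3) strain with the C4 methyl into a twist-boat of ring B with the same alignment. C11 and C12 form without control, which is harmless because both become CH2 in step 16. The selectivities needed are complete bis-enolisation before either shift, secured by the internal silyl quench at −78 °C, and rearrangement faster than ionisation of the allylic esters, secured by the neutral, non-polar, amine-buffered medium.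

**Step 16**
Reactants: 30 2,3-disubstituted succinic acid carrying unit E on C11 and unit W on C12
Product: 32 hydroquinone dimethyl ether of the target skeleton (units E and W joined by C11H2–C12H2), via bis(thiohydroxamate) ester 31 (not isolated)
Conditions: 1-hydroxypyridine-2(1H)-thione, DCC, DMAP (cat.), CH2Cl2, 0 °C to rt, dark; then PhSH (10 equiv), THF, visible light, 0 °C
Reagents that add atoms: none
Why: Two-fold Barton decarboxylation; excess coupling reagent carries the 1,2-diacid through its cyclic anhydride to the bis-ester. Each secondary radical is homoallylic and could undergo a 1,2-vinyl shift by 3-exo closure, so concentrated thiophenol is used as a fast hydrogen donor and the closure must in addition attack a fully substituted alkene carbon.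

**Step 17**
Reactants: 32 hydroquinone dimethyl ether of the target skeleton
Product: 34 hydroquinone of the target skeleton, via quinone 33 (not isolated)
Conditions: (NH4)2Ce(NO3)6 (2.5 equiv), MeCN–THF–H2O, 0 °C; then aq Na2S2O4, Et2O, rt
Reagents that add atoms: water, SMILES O
Why: Oxidative demethylation of a 1,4-dimethoxyarene to the quinone and dithionite reduction, the known way to free such hydroquinones beside hindered trisubstituted alkenes; the quinone oxygens come from water.

**Step 18**
Reactants: 34 hydroquinone of the target skeleton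
Product: 36 target bis(hydrogen sulfate), via bis(pyridinium) sulfate 35 (not isolated)
Conditions: SO3·pyridine (6 equiv), pyridine, rt; then cation-exchange resin (H+ form), MeOH–H2O, 0 °C
Reagents that add atoms: sulfur trioxide–pyridine complex, SMILES [O-]S(=O)(=O)[n+]1ccccc1
Why: O-Sulfation of both phenols with the pyridine complex of SO3 under basic conditions, so the alkenes never see strong acid; brief cold cation exchange then gives the free acid form drawn for the target.

## Compound list

1 | 3-acetyl-3-methyloxolan-2-one (racemic) | CC(=O)C1(C)CCOC1=O | starting material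
2 | 5-bromo-3-methylpentan-2-one (racemic) | CC(=O)C(C)CCBr | intermediate
3 | 2-(4-bromobutan-2-yl)-2-methyl-1,3-dioxolane (racemic) | CC(CCBr)C1(C)OCCO1 | intermediate
4 | 4,4-dimethylcyclohex-2-en-1-one | CC1(C)CCC(=O)C=C1 | starting material
5 | [3-(2-methyl-1,3-dioxolan-2-yl)butyl]magnesium bromide | CC(CC[Mg]Br)C1(C)OCCO1 | intermediate
6 | bis[3-(2-methyl-1,3-dioxolan-2-yl)butyl]zinc | CC(CC[Zn]CCC(C)C1(C)OCCO1)C1(C)OCCO1 | intermediate
7 | (3R)-4,4-dimethyl-3-[3-(2-methyl-1,3-dioxolan-2-yl)butyl]cyclohexan-1-one | O=C1CCC(C)(C)[C@H](CCC(C)C2(C)OCCO2)C1 | intermediate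
8 | (3R)-4,4-dimethyl-3-(3-methyl-4-oxopentyl)cyclohexan-1-one | O=C1CCC(C)(C)[C@H](CCC(C)C(C)=O)C1 | intermediate
9 | (4aS,7S)-4,4,7,8-tetramethyl-3,4,4a,5,6,7-hexahydronaphthalen-1(2H)-one (eastern enone) | O=C1CCC(C)(C)[C@@H]2CC[C@H](C)C(C)=C12 | intermediate
10 | (1S,4aS,7S)-4,4,7,8-tetramethyl-1,2,3,4,4a,5,6,7-octahydronaphthalen-1-ol (eastern allylic alcohol) | O[C@H]1CCC(C)(C)[C@@H]2CC[C@H](C)C(C)=C12 | intermediate
11 | succinic anhydride | O=C1CCC(=O)O1 | starting material
12 | 4-oxo-4-{[(1S,4aS,7S)-4,4,7,8-tetramethyl-1,2,3,4,4a,5,6,7-octahydronaphthalen-1-yl]oxy}butanoic acid | OC(=O)CCC(=O)O[C@H]1CCC(C)(C)[C@@H]2CC[C@H](C)C(C)=C12 | intermediate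
13 | 2-methylcyclohex-2-en-1-one | CC1=CCCCC1=O | starting material
14 | 2-(chloromethyl)-1,4-dimethoxybenzene | COc1ccc(OC)c(CCl)c1 | starting material
15 | bromomagnesium (3R)-2,3-dimethylcyclohex-1-en-1-olate | Br[Mg]OC1=C(C)[C@H](C)CCC1 | intermediate
16 | (2S,3R)-2-(2,5-dimethoxybenzyl)-2,3-dimethylcyclohexan-1-one | O=C1CCC[C@@H](C)[C@]1(C)Cc1cc(OC)ccc1OC | intermediate
17 | {[(5R,6S)-6-(2,5-dimethoxybenzyl)-5,6-dimethylcyclohex-1-en-1-yl]oxy}trimethylsilane | C[Si](C)(C)OC1=CCC[C@@H](C)[C@]1(C)Cc1cc(OC)ccc1OC | intermediate
18 | (5R,6S)-6-(2,5-dimethoxybenzyl)-5,6-dimethylcyclohex-2-en-1-one | O=C1C=CC[C@@H](C)[C@]1(C)Cc1cc(OC)ccc1OC | intermediate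
19 | 2-(3-chloropropyl)-2-methyl-1,3-dioxolane | CC1(CCCCl)OCCO1 | starting material
20 | [3-(2-methyl-1,3-dioxolan-2-yl)propyl]magnesium chloride | CC1(CCC[Mg]Cl)OCCO1 | intermediate
21 | (5R,6S)-6-(2,5-dimethoxybenzyl)-5,6-dimethyl-1-[3-(2-methyl-1,3-dioxolan-2-yl)propyl]cyclohex-2-en-1-ol (C1 epimers) | OC1(CCCC2(C)OCCO2)C=CC[C@@H](C)[C@]1(C)Cc1cc(OC)ccc1OC | intermediate
22 | (4S,5R)-4-(2,5-dimethoxybenzyl)-4,5-dimethyl-3-[3-(2-methyl-1,3-dioxolan-2-yl)propyl]cyclohex-2-en-1-one | O=C1C=C(CCCC2(C)OCCO2)[C@@](C)(Cc3cc(OC)ccc3OC)[C@H](C)C1 | intermediate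
23 | (3S,4S,5R)-4-(2,5-dimethoxybenzyl)-4,5-dimethyl-3-[3-(2-methyl-1,3-dioxolan-2-yl)propyl]cyclohexan-1-one | O=C1C[C@H](CCCC2(C)OCCO2)[C@@](C)(Cc3cc(OC)ccc3OC)[C@H](C)C1 | intermediate
24 | (3S,4S,5R)-4-(2,5-dimethoxybenzyl)-4,5-dimethyl-3-(4-oxopentyl)cyclohexan-1-one | O=C1C[C@H](CCCC(C)=O)[C@@](C)(Cc2cc(OC)ccc2OC)[C@H](C)C1 | intermediate
25 | (3R,4S,4aR)-4-(2,5-dimethoxybenzyl)-3,4,8-trimethyl-3,4,4a,5,6,7-hexahydronaphthalen-1(2H)-one (western enone) | O=C1C[C@@H](C)[C@](C)(Cc2cc(OC)ccc2OC)[C@H]2CCCC(C)=C12 | intermediate
26 | (1S,3R,4S,4aR)-4-(2,5-dimethoxybenzyl)-3,4,8-trimethyl-1,2,3,4,4a,5,6,7-octahydronaphthalen-1-ol (western allylic alcohol) | O[C@H]1C[C@@H](C)[C@](C)(Cc2cc(OC)ccc2OC)[C@H]2CCCC(C)=C12 | intermediate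
27 | mixed succinate diester: butanedioate of alcohol 10 (through O on E-C1) and alcohol 26 (through O on W-C6) | O=C(CCC(=O)O[C@H]1CCC(C)(C)[C@@H]2CC[C@H](C)C(C)=C12)O[C@H]1C[C@@H](C)[C@](C)(Cc2cc(OC)ccc2OC)[C@H]2CCCC(C)=C12 | intermediate
28 | bis(trimethylsilyl ketene acetal) of 27 (1,4-bis(allyloxy)-1,4-bis(trimethylsilyloxy)buta-1,3-diene; alkene geometry unassigned) | C[Si](C)(C)OC(O[C@H]1CCC(C)(C)[C@@H]2CC[C@H](C)C(C)=C12)=CC=C(O[Si](C)(C)C)O[C@H]1C[C@@H](C)[C@](C)(Cc2cc(OC)ccc2OC)[C@H]2CCCC(C)=C12 | intermediate
29 | bis(trimethylsilyl) ester of diacid 30 | C[C@@H]1CC=C2[C@H](CCC[C@@]2(C)C(C(=O)O[Si](C)(C)C)C(C(=O)O[Si](C)(C)C)[C@@]2(C)C3=CCCC(C)(C)[C@@H]3CC[C@@H]2C)[C@@]1(C)Cc1cc(OC)ccc1OC | intermediate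
30 | 2,3-disubstituted succinic acid: C11 bears unit E through E-C9 (9β-Me, 8β-Me, 5α-H, C1=C10 alkene), C12 bears unit W through W-C4 (4β-Me, C5=C6 alkene, 10β-H, 9α-Me, 9β-(2,5-dimethoxybenzyl), 8α-Me) | C[C@@H]1CC=C2[C@H](CCC[C@@]2(C)C(C(=O)O)C(C(=O)O)[C@@]2(C)C3=CCCC(C)(C)[C@@H]3CC[C@@H]2C)[C@@]1(C)Cc1cc(OC)ccc1OC | intermediate
31 | bis(2-thioxopyridin-1(2H)-yl) ester of diacid 30 | C[C@@H]1CC=C2[C@H](CCC[C@@]2(C)C(C(=O)ON3C=CC=CC3=S)C(C(=O)ON3C=CC=CC3=S)[C@@]2(C)C3=CCCC(C)(C)[C@@H]3CC[C@@H]2C)[C@@]1(C)Cc1cc(OC)ccc1OC | intermediate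
32 | hydroquinone dimethyl ether of the target skeleton (units E and W joined by C11H2–C12H2; arene = 2,5-dimethoxyphenyl) | C[C@@H]1CC=C2[C@H](CCC[C@@]2(C)CC[C@@]2(C)C3=CCCC(C)(C)[C@@H]3CC[C@@H]2C)[C@@]1(C)Cc1cc(OC)ccc1OC | intermediate
33 | 2-substituted 1,4-benzoquinone of the target skeleton | C[C@@H]1CC=C2[C@H](CCC[C@@]2(C)CC[C@@]2(C)C3=CCCC(C)(C)[C@@H]3CC[C@@H]2C)[C@@]1(C)CC1=CC(=O)C=CC1=O | intermediate
34 | 2-substituted benzene-1,4-diol (hydroquinone) of the target skeleton | C[C@@H]1CC=C2[C@H](CCC[C@@]2(C)CC[C@@]2(C)C3=CCCC(C)(C)[C@@H]3CC[C@@H]2C)[C@@]1(C)Cc1cc(O)ccc1O | intermediate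
35 | bis(pyridinium) salt of the target bis(sulfate) | C[C@@H]1CC=C2[C@H](CCC[C@@]2(C)CC[C@@]2(C)C3=CCCC(C)(C)[C@@H]3CC[C@@H]2C)[C@@]1(C)Cc1cc(OS(=O)(=O)[O-])ccc1OS(=O)(=O)[O-].c1cc[nH+]cc1.c1cc[nH+]cc1 | intermediate
36 | target: 2-[(unit W C9)methyl]benzene-1,4-diyl bis(hydrogen sulfate), unit W joined through C12–C11 to unit E | C[C@@H]1CC=C2[C@H](CCC[C@@]2(C)CC[C@@]2(C)C3=CCCC(C)(C)[C@@H]3CC[C@@H]2C)[C@@]1(C)Cc1cc(OS(=O)(=O)O)ccc1OS(=O)(=O)O | target

## Step count and weak points

Total: 18 steps. Longest linear sequence: 12 steps (steps 7–18, from 13). The eastern branch is steps 1–6.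

**Step 15 (key step).**
- Risk: bis-enolisation may stop after one arm. The second shift has to form a bond between a carbon that already carries the first bulky decalin and a tetrasubstituted alkene terminus, and in unit W it must pass through a twist-boat. Ionisation of the allylic ester to an allyl cation with elimination to a diene, or loss of ketene from the silyl ketene acetal, could then win.
- Fallback (sets out from 12 and 26, returns at 32): make the two bonds one at a time, so that the second enolate carbon is an unhindered CH2.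
  - Dianionic Ireland–Claisen rearrangement of half-ester 12 (LDA 2.2 equiv, TMSCl) gives the eastern succinic acid F1.
  - Steglich esterification of its unhindered CH2CO2H with 26 gives half-ester F2.
  - Barton decarboxylation of the hindered acid gives the western allyl ester F3.
  - A single Ireland–Claisen rearrangement gives the mono-acid F4.
  - A second Barton decarboxylation gives 32.

**Step 16.**
- Risk: ester formation at two neopentyl-type carboxyls may stall at the cyclic anhydride or the mono-ester, and radical 1,2-vinyl migration (3-exo closure, reopening to a tertiary radical) could compete with hydrogen transfer and scramble the skeleton next to a quaternary centre.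
- Fallback (sets out from 30, returns at 32): oxidative bis-decarboxylation with Pb(OAc)4, pyridine and O2 in benzene at 60 °C gives the trans-alkene F5, in which loss of the second CO2 from the β-carboxy intermediate is faster than rearrangement. Diimide (2-nitrobenzenesulfonylhydrazide, Et3N) then reduces only the 1,2-disubstituted alkene to give 32.

**Step 13.**
- Risk: poor facial selectivity. The wanted 6α-alcohol is the more strained one (A(1,3) strain with the C4 methyl), and hydride delivery from the α-face would give the 6β-epimer, which would later place the tether on the wrong face of W-C4.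
- Fallback (sets out from 25, returns at 26): take the 6β-alcohol F6, invert it by Mitsunobu reaction with 4-nitrobenzoic acid to the 4-nitrobenzoate F7, and cleave with K2CO3 in MeOH to 26.

**Step 4.**
- Risk: incomplete equilibration at E-C8, or too small an energy gap between the pseudoaxial and pseudoequatorial methyl epimers.
- Fallback (sets out from 9, returns at 9): separation and recycling instead of a single pass. Carry the mixture through step 5, separate 10 from its C8-epimeric alcohol F8, oxidise F8 with MnO2 to the epimeric enone F9, and resubmit F9 to KOH in MeOH to regenerate 9.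

**Step 7.**
- Risk: insufficient enantioselectivity in the conjugate addition to the α-substituted enone, and O-alkylation or proton transfer in place of C-benzylation of the hindered magnesium enolate.
- Fallback (sets out from 13 and 14, returns at 18): resolution instead of asymmetric catalysis.
  - Me2CuLi addition, then benzylation of the lithium enolate in THF–HMPA, gives the racemic ketone F10.
  - The conditions of step 8 give the racemic enone F11.
  - CBS reduction with the (R)-catalyst turns the two enantiomers into diastereomeric allylic alcohols; the (1S,5R,6S)-alcohol F12 is separated.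
  - MnO2 oxidation of F12 gives 18.

## Further compounds

F1 | step 15 | 2-(unit E C9-yl)butanedioic acid (9β-Me, 8β-Me, 5α-H, C1=C10 alkene; C11 undefined) | OC(=O)CC(C(=O)O)[C@@]1(C)C2=CCCC(C)(C)[C@@H]2CC[C@@H]1C
F2 | step 15 | half-ester of F1 with 26 at the unhindered carboxyl | OC(=O)C(CC(=O)O[C@H]1C[C@@H](C)[C@](C)(Cc2cc(OC)ccc2OC)[C@H]2CCCC(C)=C12)[C@@]1(C)C2=CCCC(C)(C)[C@@H]2CC[C@@H]1C
F3 | step 15 | ester of 26 with 3-(unit E C9-yl)propanoic acid | O=C(CC[C@@]1(C)C2=CCCC(C)(C)[C@@H]2CC[C@@H]1C)O[C@H]1C[C@@H](C)[C@](C)(Cc2cc(OC)ccc2OC)[C@H]2CCCC(C)=C12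
F4 | step 15 | mono-acid with CO2H on C12 (units E and W joined by C11H2–C12H(CO2H); C12 undefined) | C[C@@H]1CC=C2[C@H](CCC[C@@]2(C)C(C(=O)O)C[C@@]2(C)C3=CCCC(C)(C)[C@@H]3CC[C@@H]2C)[C@@]1(C)Cc1cc(OC)ccc1OC
F5 | step 16 | (E)-C11=C12 alkene analogue of 32 | C[C@@H]1CC=C2[C@H](CCC[C@@]2(C)/C=C/[C@@]2(C)C3=CCCC(C)(C)[C@@H]3CC[C@@H]2C)[C@@]1(C)Cc1cc(OC)ccc1OC
F6 | step 13 | (1R,3R,4S,4aR)-4-(2,5-dimethoxybenzyl)-3,4,8-trimethyl-1,2,3,4,4a,5,6,7-octahydronaphthalen-1-ol (6β-epimer of 26) | O[C@@H]1C[C@@H](C)[C@](C)(Cc2cc(OC)ccc2OC)[C@H]2CCCC(C)=C12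
F7 | step 13 | 4-nitrobenzoate of 26 | O=C(O[C@H]1C[C@@H](C)[C@](C)(Cc2cc(OC)ccc2OC)[C@H]2CCCC(C)=C12)c1ccc(cc1)[N+](=O)[O-]
F8 | step 4 | (1S,4aS,7R)-4,4,7,8-tetramethyl-1,2,3,4,4a,5,6,7-octahydronaphthalen-1-ol (C8 epimer of 10) | O[C@H]1CCC(C)(C)[C@@H]2CC[C@@H](C)C(C)=C12
F9 | step 4 | (4aS,7R)-4,4,7,8-tetramethyl-3,4,4a,5,6,7-hexahydronaphthalen-1(2H)-one (C8 epimer of 9) | O=C1CCC(C)(C)[C@@H]2CC[C@@H](C)C(C)=C12
F10 | step 7 | racemic 2-(2,5-dimethoxybenzyl)-2,3-dimethylcyclohexan-1-one (cis methyls; both enantiomers) | O=C1CCC[C@@H](C)[C@]1(C)Cc1cc(OC)ccc1OC.O=C1CCC[C@H](C)[C@@]1(C)Cc1cc(OC)ccc1OC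
F11 | step 7 | racemic 6-(2,5-dimethoxybenzyl)-5,6-dimethylcyclohex-2-en-1-one (both enantiomers) | O=C1C=CC[C@@H](C)[C@]1(C)Cc1cc(OC)ccc1OC.O=C1C=CC[C@H](C)[C@@]1(C)Cc1cc(OC)ccc1OC
F12 | step 7 | (1S,5R,6S)-6-(2,5-dimethoxybenzyl)-5,6-dimethylcyclohex-2-en-1-ol | O[C@H]1C=CC[C@@H](C)[C@]1(C)Cc1cc(OC)ccc1OC
A1 | alternative 1 | unit E C9-carbaldehyde (9β-Me, 8β-Me, 5α-H, C1=C10 alkene) | O=C[C@@]1(C)C2=CCCC(C)(C)[C@@H]2CC[C@@H]1C
A2 | alternative 1 | unit W C4-methyl 1-phenyl-1H-tetrazol-5-yl sulfone (arene as dimethyl ether) | C[C@@H]1CC=C2[C@H](CCC[C@@]2(C)CS(=O)(=O)c2nnnn2-c2ccccc2)[C@@]1(C)Cc1cc(OC)ccc1OC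
A3 | alternative 1 | (E)-C11=C12 alkene from A1 and A2 | C[C@@H]1CC=C2[C@H](CCC[C@@]2(C)/C=C/[C@@]2(C)C3=CCCC(C)(C)[C@@H]3CC[C@@H]2C)[C@@]1(C)Cc1cc(OC)ccc1OC
A4 | alternative 2 | unit W 4-methyl-Δ4-3-ketone (10β-H, 9α-Me, 9β-(2,5-dimethoxybenzyl), 8α-Me) | O=C1CC[C@H]2C(=C1C)CC[C@@H](C)[C@]2(C)Cc1cc(OC)ccc1OC
A5 | alternative 2 | unit E C9-(2-iodoethyl) compound | ICC[C@@]1(C)C2=CCCC(C)(C)[C@@H]2CC[C@@H]1C
A6 | alternative 2 | 3-keto derivative of 32 (4β-Me, 4α-tether, C5=C6 alkene) | O=C1CC[C@H]2C(=CC[C@@H](C)[C@]2(C)Cc2cc(OC)ccc2OC)[C@]1(C)CC[C@@]1(C)C2=CCCC(C)(C)[C@@H]2CC[C@@H]1C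
A7 | alternative 3 | 2-(5,5,8a-trimethyl-2-methylidenedecahydronaphthalen-1-yl)ethanol with the drimane configuration (5α-H, 9α-H, 10β-Me) | OCC[C@H]1C(=C)CC[C@H]2C(C)(C)CCC[C@]12C
A8 | alternative 3 | unit E C9-(2-hydroxyethyl) compound (9β-Me, 8β-Me, 5α-H, C1=C10 alkene) | OCC[C@@]1(C)C2=CCCC(C)(C)[C@@H]2CC[C@@H]1C
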